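We start from a leftover: the free monomer still unbound at the end, subtracted from the charge, gives the monomer in chains together with what went to spent initiator A, so we need the time living ends stood in the flask and the number of chains that share the monomer.

- west: free monomer 2.0 mM; initiator 0.2 mol%; time 4.0 min
- south: free monomer 2.0 mM; initiator 0.12 mol%; time 4.0 min

    free monomer + initiator → living end + monomer in chains (k1 = 28 M⁻¹ s⁻¹)
    free monomer + living end → monomer in chains + living end, rate k2*[living end]*[free monomer] (k2 = 13000 M⁻¹ s⁻¹)
    free monomer + initiator → spent initiator A (k3 = 28 M⁻¹ s⁻¹)
    2 living end → dead end B (k4 = 1.8 × 10⁵ M⁻¹ s⁻¹)

* which of the two ends with the longer chains by the average number of monomer units in a chain (chains begun, living or dead) ("neither" if they lie within 10 %) (west / south / neither)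
* average number of monomer units in a chain (chains begun, living or dead) at the end, west
* average number of monomer units in a chain (chains begun, living or dead) at the end, south

- a step written with two of one species runs at k times the square of its concentration and takes two of it each time
- the average divides the monomer in chains by the number of chains begun, living and dead together
- run time (west): 4.0 min

The ledger of initiator for west closes thus, the two steps that take initiator having equal constants:

- charged: 0.00400 mM
- to spent initiator A: 0.00200 mM
- chains begun: 0.00200 mM
- still living at the end, from the second-order fall: 1.16 × 10⁻⁵ mM
- dead end B, two chains each: 9.94 × 10⁻⁴ mM

In west, initiator fades with a time 8.93 s at the charged free monomer, while a living end lasts 3.52 s at the starting supply. Because a living end lasts a shorter time than initiator takes to fade, living ends follow the square root of their supply and fade with 17.9 s. Their time integral, counted in units of one over the pairing rate, has a burst term and a tail term, roughly joined: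

- burst: 5.07
- tail: 2.60
- sum: 7.67

We call this sum the dose, the lifetime of living ends summed over the run. Multiplied by 0.0361, it is the logarithm of charged over left free monomer. So west reacts 24.2 %, and its chains average 242.

South has 0.00120 mM of chains begun and a dose of 6.53, which is less than the dose of west. It reacts 21.0 % and averages 350, so we expect south.

The forecast, with figures a little apart from ours, said south, with 237 (225 to 250) for west and 332 (315 to 350) for south, reasoning that “exactly half of it starts chains”.

The simulation gives south, with 238 for west and 332 for south. West holds 76.1 % of its free monomer at 4.00 min. Read back through the same ratio, that leftover gives a dose of 7.57, against our 7.67.

Now take the neighbour like west but with 5.0 mM of free monomer. The burst term keeps its value and the tail gains the logarithm of the charge ratio, so the dose is 8.59 and the length 267. The computed flask gives 265, with 73 % of its free monomer left.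

The numbers are those of an exercise; the flask was simulated.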